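**Retrosynthetic overview** (longipinane numbering: C1=O, C2=C3(Me), bridgeheads C4 and C11, C5, C6(Me)2, C7 and C9 esters, quaternary C10)
1. Target ⇒ a 3-oxo-15-nor-longipin-1-ene diester by MeMgBr addition and oxidative 1,3-carbonyl transposition; the 3-oxo group stands in for the C3 cation of the biosynthetic pathway and steers both ring closures.
2. Cyclobutane, formed last (C4–C10, the himachalyl-to-longipinyl bond): the ketone enolate carbon C4 opens a 9,10-epoxide at its tertiary carbon (4-exo), which also delivers the C9 oxygen.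
3. Seven-membered ring, formed before it (C5–C6, the farnesyl C1–C11 bond): a tertiary radical from a Shi epoxide (which becomes C7–OH) adds to the enone carbon of a 4-substituted cyclohexenone.
4. The six-membered ring is purchased; the chain comes from a bisabolene-type Wittig reaction and the ring stereocentre from a chiral-base desymmetrisation; ring order is six (given), then seven, then four.

Assumption: ketone 3 is taken as a catalogue building block, and the (S,S)-amide is assumed to give the (4R)-enol silane by analogy with 4-tert-butylcyclohexanone (the antipodal amide is used if the sense is opposite).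

**Step 1**
Reactants: 1 5-bromo-2-methylpent-2-ene
Product: 2 (4-methylpent-3-en-1-yl)triphenylphosphonium bromide
Conditions: PPh3, MeCN, 80 °C
Reagents that add atoms: triphenylphosphine, c1ccc(cc1)P(c1ccccc1)c1ccccc1
Why: SN2 quaternisation of the phosphine by the primary bromide (phosphonium salt formation for a Wittig reaction) creates no stereocentre.

**Step 2**
Reactants: 2 (4-methylpent-3-en-1-yl)triphenylphosphonium bromide; 3 1-(1,4-dioxaspiro[4.5]decan-8-yl)ethan-1-one
Product: 6 4-[(2Z)-6-methylhepta-2,5-dien-2-yl]cyclohexan-1-one, via phosphorus ylide 4 (not isolated), via ketal diene 5 (not isolated)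
Conditions: NaN(SiMe3)2, THF, −78 °C to rt; then 3, 0 °C to rt; then 1 M HCl, THF, rt
Reagents that add atoms: water, O
Why: Wittig olefination of the methyl ketone by a non-stabilised ylide under lithium-free conditions favours the (Z)-trisubstituted alkene (the alpha-bisabolene Wittig reaction, ylide substituent cis to the larger ketone substituent), the minor (E)-isomer is removed by chromatography, and acid hydrolysis of the ketal then frees the ring ketone.

**Step 3**
Reactants: 6 4-[(2Z)-6-methylhepta-2,5-dien-2-yl]cyclohexan-1-one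
Product: 8 (4R)-4-[(2Z)-6-methylhepta-2,5-dien-2-yl]cyclohex-2-en-1-one, via silyl enol ether 7 (not isolated)
Conditions: lithium (S,S)-bis(1-phenylethyl)amide (amine + n-BuLi), LiCl, Me3SiCl, THF, −100 °C; then Pd(OAc)2, MeCN, rt
Reagents that add atoms: none
Why: Enantiotopic-proton-selective deprotonation of the prochiral 4-substituted cyclohexanone by the chiral lithium amide with in situ silylation (Koga–Simpkins desymmetrisation) fixes the ring stereocentre, and Saegusa–Ito oxidation of the enol silane by divalent palladium places the enone double bond next to that centre.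

**Step 4**
Reactants: 8 (4R)-4-[(2Z)-6-methylhepta-2,5-dien-2-yl]cyclohex-2-en-1-one
Product: 9 (4R)-4-{(2Z)-4-[(2R)-3,3-dimethyloxiran-2-yl]but-2-en-2-yl}cyclohex-2-en-1-one
Conditions: D-fructose-derived Shi ketone (30 mol %), Oxone (2KHSO5·KHSO4·K2SO4), K2CO3, Bu4NHSO4, MeCN–CH2(OMe)2–aqueous buffer pH 10.5, 0 °C
Reagents that add atoms: potassium peroxymonosulfate, [K+].[O-]S(=O)(=O)OO
Why: Shi asymmetric epoxidation through the spiro dioxirane transition state oxidises the terminal prenyl-type alkene, which is less hindered than the ring-bound alkene and far more electron-rich than the enone, and sets the (R)-configured oxygen-bearing carbon under catalyst control.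

**Step 5**
Reactants: 9 (4R)-4-{(2Z)-4-[(2R)-3,3-dimethyloxiran-2-yl]but-2-en-2-yl}cyclohex-2-en-1-one
Product: 10 (4aR,8R,9aS)-8-hydroxy-5,9,9-trimethyl-1,3,4,4a,7,8,9,9a-octahydro-2H-benzo[7]annulen-2-one
Conditions: (C5H5)2TiCl2 (20 mol %), Mn dust, 2,4,6-collidine hydrochloride, THF, rt, slow addition of 9
Reagents that add atoms: none
Why: Nugent–RajanBabu reductive epoxide opening by trivalent titanium gives the tertiary beta-titanoxy radical, which closes the seven-membered ring by 7-exo Giese addition to the enone carbon next to the ring stereocentre (the cis-alkene tether reaches only the face it is attached to, hence the cis ring fusion), and the titanium enolate is then protonated by collidinium.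

**Step 6**
Reactants: 10 (4aR,8R,9aS)-8-hydroxy-5,9,9-trimethyl-1,3,4,4a,7,8,9,9a-octahydro-2H-benzo[7]annulen-2-one
Product: 11 (4aR,8R,9aS)-5,9,9-trimethyl-2-oxo-2,3,4,4a,7,8,9,9a-octahydro-1H-benzo[7]annulen-8-yl (2Z)-2-methylbut-2-enoate
Conditions: angelic acid, 2,4,6-trichlorobenzoyl chloride, Et3N, toluene, rt; then 10, 80 °C
Reagents that add atoms: angelic acid [(2Z)-2-methylbut-2-enoic acid], C/C=C(/C)C(=O)O
Why: Yamaguchi-type mixed-anhydride esterification without a nucleophilic amine catalyst acylates the hindered secondary alcohol with retention at the carbinol carbon and without Z-to-E isomerisation of the angelate.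

**Step 7**
Reactants: 11 (4aR,8R,9aS)-5,9,9-trimethyl-2-oxo-2,3,4,4a,7,8,9,9a-octahydro-1H-benzo[7]annulen-8-yl (2Z)-2-methylbut-2-enoate
Product: 13 (4aR,8R,9aS)-5,9,9-trimethyl-2-oxo-2,4a,7,8,9,9a-hexahydro-1H-benzo[7]annulen-8-yl (2Z)-2-methylbut-2-enoate, via silyl enol ether 12 (not isolated)
Conditions: LiN(SiMe3)2, Me3SiCl, THF, −78 °C; then Pd(OAc)2, MeCN, rt
Reagents that add atoms: none
Why: Kinetic deprotonation takes the unhindered methylene remote from the ring-fusion carbon that carries the quaternary centre, and Saegusa–Ito oxidation of that enol silane installs a second enone double bond that later blocks enolisation on this side and carries the carbonyl transposition, leaving all stereocentres untouched.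

**Step 8**
Reactants: 13 (4aR,8R,9aS)-5,9,9-trimethyl-2-oxo-2,4a,7,8,9,9a-hexahydro-1H-benzo[7]annulen-8-yl (2Z)-2-methylbut-2-enoate
Product: 14 (4aR,5S,6R,8R,9aS)-5,6-epoxy-5,9,9-trimethyl-2-oxo-2,4a,5,6,7,8,9,9a-octahydro-1H-benzo[7]annulen-8-yl (2Z)-2-methylbut-2-enoate
Conditions: mCPBA, NaHCO3, CH2Cl2, 0 °C
Reagents that add atoms: 3-chloroperoxybenzoic acid, OOC(=O)c1cccc(Cl)c1
Why: Prilezhaev epoxidation is chemoselective for the only electron-rich alkene and is expected on the convex face of the cis-fused bicycle, anti to the cyclohexenone ring, which puts the oxygen opposite to the later carbon nucleophile.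

**Step 9**
Reactants: 14 (4aR,5S,6R,8R,9aS)-5,6-epoxy-5,9,9-trimethyl-2-oxo-2,4a,5,6,7,8,9,9a-octahydro-1H-benzo[7]annulen-8-yl (2Z)-2-methylbut-2-enoate
Product: 17 (4S,5R,7R,9R,10S,11R)-7-[(2Z)-2-methylbut-2-enoyloxy]-9-(3-methylbutanoyloxy)-15-norlongipin-1-en-3-one, via potassium enolate 15 (not isolated), via potassium alkoxide 16 (not isolated)
Conditions: KN(SiMe3)2, THF, −78 °C to 0 °C; then (Me2CHCH2CO)2O, −78 °C to rt
Reagents that add atoms: 3-methylbutanoic anhydride, CC(C)CC(=O)OC(=O)CC(C)C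
Why: Proposed new method: the kinetic alpha-prime enolate of the enone (the only enolisable alpha position) attacks the tertiary epoxide carbon in a 4-exo-tet SN2 opening with inversion, which forms the cyclobutane and releases the secondary alkoxide anti to the new bond for acylation in the same flask, the closest known reaction type being the Stork epoxynitrile cyclisation, where 4-exo closure onto the more substituted epoxide carbon beats 5-endo closure.

**Step 10**
Reactants: 17 (4S,5R,7R,9R,10S,11R)-7-[(2Z)-2-methylbut-2-enoyloxy]-9-(3-methylbutanoyloxy)-15-norlongipin-1-en-3-one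
Product: 18 (3S,4S,5R,7R,9R,10S,11R)-3-hydroxy-7-[(2Z)-2-methylbut-2-enoyloxy]-9-(3-methylbutanoyloxy)longipin-1-ene
Conditions: MeMgBr, CeCl3, THF, −78 °C
Reagents that add atoms: methylmagnesium bromide, C[Mg]Br
Why: Cerium-mediated 1,2-addition of the methyl nucleophile to the enone carbonyl is much faster than attack on the two hindered esters at −78 °C and occurs anti to the bridge methyl group, although the new carbinol centre is erased in the next step.

**Step 11**
Reactants: 18 (3S,4S,5R,7R,9R,10S,11R)-3-hydroxy-7-[(2Z)-2-methylbut-2-enoyloxy]-9-(3-methylbutanoyloxy)longipin-1-ene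
Product: 19 (4R,5S,7R,9R,10R,11R)-7-[(2Z)-2-methylbut-2-enoyloxy]-9-(3-methylbutanoyloxy)longipin-2-en-1-one (target)
Conditions: pyridinium chlorochromate (C5H5NH)[CrO3Cl], NaOAc, 4 Å molecular sieves, CH2Cl2, rt
Reagents that add atoms: pyridinium chlorochromate, [O-][Cr](=O)(=O)Cl.c1cc[nH+]cc1
Why: Dauben–Babler oxidative 1,3-transposition (chromate ester, [3,3]-shift, oxidation) moves the oxygen to the other allylic terminus and gives the beta-methyl enone of the target, while the six stereocentres of the target are not touched and keep their configuration.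

**Compound list**
1 | 5-bromo-2-methylpent-2-ene | CC(C)=CCCBr | starting material
2 | (4-methylpent-3-en-1-yl)triphenylphosphonium bromide | CC(C)=CCC[P+](c1ccccc1)(c1ccccc1)c1ccccc1.[Br-] | intermediate
3 | 1-(1,4-dioxaspiro[4.5]decan-8-yl)ethan-1-one | CC(=O)C1CCC2(CC1)OCCO2 | starting material
4 | (4-methylpent-3-en-1-ylidene)triphenyl-λ5-phosphane | CC(C)=CCC=P(c1ccccc1)(c1ccccc1)c1ccccc1 | intermediate (not isolated)
5 | 8-[(2Z)-6-methylhepta-2,5-dien-2-yl]-1,4-dioxaspiro[4.5]decane | C1COC2(O1)CCC(CC2)/C(C)=C\CC=C(C)C | intermediate (not isolated)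
6 | 4-[(2Z)-6-methylhepta-2,5-dien-2-yl]cyclohexan-1-one | O=C1CCC(CC1)/C(C)=C\CC=C(C)C | intermediate
7 | trimethyl({(4R)-4-[(2Z)-6-methylhepta-2,5-dien-2-yl]cyclohex-1-en-1-yl}oxy)silane | C[Si](C)(C)OC1=CC[C@@H](CC1)/C(C)=C\CC=C(C)C | intermediate (not isolated)
8 | (4R)-4-[(2Z)-6-methylhepta-2,5-dien-2-yl]cyclohex-2-en-1-one | O=C1C=C[C@@H](CC1)/C(C)=C\CC=C(C)C | intermediate
9 | (4R)-4-{(2Z)-4-[(2R)-3,3-dimethyloxiran-2-yl]but-2-en-2-yl}cyclohex-2-en-1-one | O=C1C=C[C@@H](CC1)/C(C)=C\C[C@H]2OC2(C)C | intermediate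
10 | (4aR,8R,9aS)-8-hydroxy-5,9,9-trimethyl-1,3,4,4a,7,8,9,9a-octahydro-2H-benzo[7]annulen-2-one (cis-fused) | O[C@@H]1CC=C(C)[C@@H]2CCC(=O)C[C@@H]2C1(C)C | intermediate
11 | (4aR,8R,9aS)-5,9,9-trimethyl-2-oxo-2,3,4,4a,7,8,9,9a-octahydro-1H-benzo[7]annulen-8-yl (2Z)-2-methylbut-2-enoate | C/C=C(/C)C(=O)O[C@@H]1CC=C(C)[C@@H]2CCC(=O)C[C@@H]2C1(C)C | intermediate
12 | (4aR,8R,9aS)-5,9,9-trimethyl-2-[(trimethylsilyl)oxy]-4,4a,7,8,9,9a-hexahydro-1H-benzo[7]annulen-8-yl (2Z)-2-methylbut-2-enoate | C/C=C(/C)C(=O)O[C@@H]1CC=C(C)[C@@H]2CC=C(O[Si](C)(C)C)C[C@@H]2C1(C)C | intermediate (not isolated)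
13 | (4aR,8R,9aS)-5,9,9-trimethyl-2-oxo-2,4a,7,8,9,9a-hexahydro-1H-benzo[7]annulen-8-yl (2Z)-2-methylbut-2-enoate | C/C=C(/C)C(=O)O[C@@H]1CC=C(C)[C@@H]2C=CC(=O)C[C@@H]2C1(C)C | intermediate
14 | (4aR,5S,6R,8R,9aS)-5,6-epoxy-5,9,9-trimethyl-2-oxo-2,4a,5,6,7,8,9,9a-octahydro-1H-benzo[7]annulen-8-yl (2Z)-2-methylbut-2-enoate | C/C=C(/C)C(=O)O[C@@H]1C[C@H]3O[C@@]3(C)[C@@H]2C=CC(=O)C[C@@H]2C1(C)C | intermediate
15 | potassium (4aR,5S,6R,8R,9aS)-5,6-epoxy-5,9,9-trimethyl-8-{[(2Z)-2-methylbut-2-enoyl]oxy}-5,6,7,8,9,9a-hexahydro-4aH-benzo[7]annulen-2-olate | C/C=C(/C)C(=O)O[C@@H]1C[C@H]3O[C@@]3(C)[C@@H]2C=CC([O-])=C[C@@H]2C1(C)C.[K+] | intermediate (not isolated)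
16 | potassium (4S,5R,7R,9R,10S,11R)-7-[(2Z)-2-methylbut-2-enoyloxy]-3-oxo-15-norlongipin-1-en-9-olate | C/C=C(/C)C(=O)O[C@@H]1C[C@@H]([O-])[C@@]2(C)[C@@H]3C=CC(=O)[C@H]2[C@@H]3C1(C)C.[K+] | intermediate (not isolated)
17 | (4S,5R,7R,9R,10S,11R)-7-[(2Z)-2-methylbut-2-enoyloxy]-9-(3-methylbutanoyloxy)-15-norlongipin-1-en-3-one | C/C=C(/C)C(=O)O[C@@H]1C[C@@H](OC(=O)CC(C)C)[C@@]2(C)[C@@H]3C=CC(=O)[C@H]2[C@@H]3C1(C)C | intermediate
18 | (3S,4S,5R,7R,9R,10S,11R)-3-hydroxy-7-[(2Z)-2-methylbut-2-enoyloxy]-9-(3-methylbutanoyloxy)longipin-1-ene | C/C=C(/C)C(=O)O[C@@H]1C[C@@H](OC(=O)CC(C)C)[C@@]2(C)[C@@H]3C=C[C@](C)(O)[C@H]2[C@@H]3C1(C)C | intermediate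
19 | (4R,5S,7R,9R,10R,11R)-7-[(2Z)-2-methylbut-2-enoyloxy]-9-(3-methylbutanoyloxy)longipin-2-en-1-one | C/C=C(/C)C(=O)O[C@@H]1C[C@@H](OC(=O)CC(C)C)[C@@]2(C)[C@@H]3C(=O)C=C(C)[C@H]2[C@@H]3C1(C)C | target

**Step count and risk**
Total steps: 11. Longest linear sequence: 11 steps (1 to 19); 10 steps from 3.

The three steps most likely to fail are steps 9, 5 and 8.

Step 9 (cyclobutane closure) may give vinylogous beta-elimination of the epoxide through the gamma-dienolate, or no closure at the tertiary carbon. The fallback changes from an anionic to a cationic closure and sets out from 14. The alpha-prime enolate is trapped at −78 °C with Me3SiCl (KN(SiMe3)2, THF) to give the silyloxy diene (4aR,5S,6R,8R,9aS)-5,6-epoxy-5,9,9-trimethyl-2-[(trimethylsilyl)oxy]-5,6,7,8,9,9a-hexahydro-4aH-benzo[7]annulen-8-yl (2Z)-2-methylbut-2-enoate F1. The epoxide is then ionised with TiCl4 in CH2Cl2 at −78 °C so that the enol silane captures the tertiary cation (Mukaiyama-type epoxide–enol silane cyclisation), giving after aqueous work-up (4S,5R,7R,9R,10S,11R)-9-hydroxy-7-[(2Z)-2-methylbut-2-enoyloxy]-15-norlongipin-1-en-3-one F2. Acylation with 3-methylbutanoyl chloride and pyridine comes back to the route at 17.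

Step 5 (seven-membered ring) may lose to reduction or elimination of the tertiary radical by trivalent titanium, or to hydrogen transfer from the doubly allylic ring CH. The fallback replaces metal-mediated epoxide homolysis by a halide-based chain cyclisation and sets out from 9. MgBr2·OEt2 in Et2O at −20 °C opens the epoxide at its tertiary carbon to give (4R)-4-[(2Z,5R)-6-bromo-5-hydroxy-6-methylhept-2-en-2-yl]cyclohex-2-en-1-one F3. Slow addition of Bu3SnH and AIBN in toluene at 80 °C then generates the same tertiary radical for the 7-exo Giese closure and comes back to the route at 10.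

Step 8 (epoxide face) may put the oxygen on the face syn to the cyclohexenone ring, which makes step 9 impossible. The fallback inverts the facial outcome through a halohydrin and sets out from 13. NBS in THF–water at 0 °C forms the bromonium ion on the face the peracid prefers, and water opens it at the tertiary carbon from the other face to give (4aR,5S,6S,8R,9aS)-6-bromo-5-hydroxy-5,9,9-trimethyl-2-oxo-2,4a,5,6,7,8,9,9a-octahydro-1H-benzo[7]annulen-8-yl (2Z)-2-methylbut-2-enoate F4. K2CO3 in acetone closes the ring with inversion at the bromine-bearing carbon and comes back to the route at 14.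

**Further compounds**
F1 | step 9 | (4aR,5S,6R,8R,9aS)-5,6-epoxy-5,9,9-trimethyl-2-[(trimethylsilyl)oxy]-5,6,7,8,9,9a-hexahydro-4aH-benzo[7]annulen-8-yl (2Z)-2-methylbut-2-enoate | C/C=C(/C)C(=O)O[C@@H]1C[C@H]3O[C@@]3(C)[C@@H]2C=CC(O[Si](C)(C)C)=C[C@@H]2C1(C)C
F2 | step 9 | (4S,5R,7R,9R,10S,11R)-9-hydroxy-7-[(2Z)-2-methylbut-2-enoyloxy]-15-norlongipin-1-en-3-one | C/C=C(/C)C(=O)O[C@@H]1C[C@@H](O)[C@@]2(C)[C@@H]3C=CC(=O)[C@H]2[C@@H]3C1(C)C
F3 | step 5 | (4R)-4-[(2Z,5R)-6-bromo-5-hydroxy-6-methylhept-2-en-2-yl]cyclohex-2-en-1-one | O=C1C=C[C@@H](CC1)/C(C)=C\C[C@@H](O)C(C)(C)Br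
F4 | step 8 | (4aR,5S,6S,8R,9aS)-6-bromo-5-hydroxy-5,9,9-trimethyl-2-oxo-2,4a,5,6,7,8,9,9a-octahydro-1H-benzo[7]annulen-8-yl (2Z)-2-methylbut-2-enoate | C/C=C(/C)C(=O)O[C@@H]1C[C@H](Br)[C@@](C)(O)[C@@H]2C=CC(=O)C[C@@H]2C1(C)C
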